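You have put less Z into the north flask than Q, 9.50 mM against 10 mM. If one Z makes one D, which is the assumption I book on, D in this flask can't pass 95.0% of the Q charged.

common to all: Q 10 mM; temperature 40 °C
- north: Z 9.5 mM; L 2 mM; the very flask that is asked about, followed so far
- south-east: Z 14 mM; L 2 mM; run made earlier
- flask: Z 9.50 mM; L 2.00 mM; time 5.0 d

| run | time / h | D / % | Q / % |
|---|---|---|---|
| north | 10.0 | 43.0 | 19.4 |
| north | 15.0 | 48.4 | 12.0 |
| north | 25.0 | 54.3 | 6.4 |
| north | 40.0 | 59.9 | 4.3 |
| north | 72.0 | 65.8 | 3.3 |
| north | 120 | 73.2 | 1.7 |
| south-east | 0.500 | 6.5 | 88.5 |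
| south-east | 1.50 | 15.1 | 71.6 |
| south-east | 3.00 | 27.9 | 52.6 |
| south-east | 5.00 | 36.9 | 36.9 |
| south-east | 6.00 | 40.8 | 29.6 |
| south-east | 8.00 | 46.3 | 21.0 |

(readings scatter by 0.5 percentage points)

- D that was removed still counts
- the earlier runs do not show what temperature does; that part of a forecast is a guess
- additions bring no volume worth counting

- Thursday's: at 5.0 d raise the temperature by 20 K, then wait 2.5 d
- Sunday's: change nothing and wait 2.5 d more
- Friday's: at 5.0 d take out 90% of the D then present, then wait 2.5 d
- Tuesday's: at 5.0 d add Z, 50.0% of the amount charged, then wait 2.5 d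

* D, in percent of the Q first charged, at 5.0 d
* what to do for the largest gain in D; "none" if nothing gains more than 2 percentage points (Thursday's / Sunday's / Friday's / Tuesday's / none)
* D present, with what was taken out counted in, in percent of the Q first charged, after Thursday's
* D present, with what was taken out counted in, in percent of the Q first charged, after Friday's

So keep a ledger of Z for the north flask. The first entry is the charge, 9.50 mM. The second is Z turned into D, which at 120 h, the same moment as 5.0 d, is the last reading of 73.2%, or 7.32 mM. The third is what stands free. Call it f, the free share of Z: the charge minus the D formed, divided by the charge. Here f is 22.9%, which would pay for 21.8% more D in percent of the Q charged.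

Now set the claims against that. Q still reads 1.7%, and a further 25.1% of the Q charged is in neither Q nor D. This gap is a pool you can't see, and the readings don't say what it holds. Together the claims come to 26.8%, more than the free Z covers, but that sum counts the whole gap as able to become D, and the readings don't show that it is. My own entry for D at 5.0 d is the reading itself.

The forecast gives 73% for now, chooses Thursday's, and puts D at 90% after that step and at 80% after Friday's. On the temperature it says: “+20 K probably speeds draining 3–5×, giving about 90%, though that factor is a guess.”

The flask gives 73.1%. The best step is Thursday's, gaining 9.9 percentage points and reaching 83.0%, while Friday's reaches 77.5%.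

    Q + L → G (k = 16.0 M⁻¹ h⁻¹, Ea = 64.0 kJ mol⁻¹)
    Q ⇌ X (K = 2.80, k = 0.0680 h⁻¹, Ea = 115 kJ mol⁻¹, ΔH = −26.0 kJ mol⁻¹)
    Q + Z → D, rate k3*[Q]*[Z]^0.5 (k = 1.10 M⁻⁰·⁵ h⁻¹, Ea = 62.0 kJ mol⁻¹)
    (constants at 40 °C)

The forecast and the flask part on Thursday's, 90% against 83.0%. At 120 h the flask has 23.0% of its Z left, as f said. The gap, though, holds G at 15.4% beside X at 9.51%, and the scheme writes the step to G one way. Q and X together hold 11.5%, less than the free Z covers, and added to D they make 84.6%. In the neighbour with 6.0 mM of Q and the same Z, D of 73.9% gives f = 53.3%, and that flask has 53.3% of its Z left at 120 h.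

The readings are simulated with made-up constants; noise was put on by code.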